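The strategy rests on the 1,5-diene C2=C1–C10–C5–C4=C3, that is, the vinyl group on quaternary C10 and the propenal on the adjacent ring carbon C5. This diene is read as an opened bicyclo[2.2.0]hexane, a cyclobutene once fused across C10–C5 of the cyclohexane.
Target ⇒ allylic oxidation at C15, desilylation, angeloylation of O6 and methylenation at C11 ⇒ trans 8,12-γ-lactone ⇒ C9 ketone, used for C8 hydroxylation and then reduced to the axial 9α-alcohol.
C9 ketone ⇒ 6β,15-diol ⇒ keto diester ⇒ thermal opening (C1–C4, C2–C3) and C5/C7 equilibration of a tricyclo[4.4.0.0(2,5)]decanone. The tricycle is alkylated at C7 while the diene is still masked, so no enolate ever meets the acrylate.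
Tricycle ⇒ enone–cyclobutene [2+2] photocycloaddition of (S)-4-silyloxy-3-methylcyclohexenone (from 4-methoxy-2-methylphenol) with methyl cyclobut-1-enecarboxylate (from ethyl 1-bromocyclobutanecarboxylate).
Ring order: cyclohexane (from the arene), outer cyclobutane (bought), central cyclobutane (key step). Both four-membered rings are then opened, and the γ-lactone is closed last.

Key step: step 8

Remark: elemane numbering is used (ring C10, C9, C8, C7, C6, C5; vinyl C1=C2; lactone C11, C12, C13). Because the C2–C3 bond is the one cleaved, the methylene of the propenal is C3 and its carbonyl carbon is C15. β is the face of the C10 methyl and α the opposite face.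

Step 1
Reactants: 1 4-methoxy-2-methylphenol
Product: 2 4,4-dimethoxy-2-methylcyclohexa-2,5-dien-1-one
Conditions: PhI(OAc)2, MeOH, 0 °C
Reagents that add atoms: methanol, CO
Why: Oxidative dearomatisation of a 4-methoxyphenol with a trivalent-iodine oxidant (phenol to quinone monoketal) traps the phenoxenium ion with methanol at the methoxy-bearing para carbon, the only site that gives a stable ketal.

Step 2
Reactants: 2 4,4-dimethoxy-2-methylcyclohexa-2,5-dien-1-one
Product: 3 4,4-dimethoxy-2-methylcyclohex-2-en-1-one
Conditions: H2 (1 atm), RhCl(PPh3)3 (cat.), toluene, rt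
Reagents that add atoms: none
Why: Homogeneous hydrogenation with RhCl(PPh3)3 is very sensitive to alkene substitution, so the disubstituted C7=C8 bond should be saturated and the methyl-bearing C5=C10 bond kept, as in the 1,2-selective reduction of steroidal 1,4-dien-3-ones, while the neutral medium avoids loss of methanol and rearomatisation.

Step 3
Reactants: 3 4,4-dimethoxy-2-methylcyclohex-2-en-1-one
Product: 4 (S)-4,4-dimethoxy-2-methylcyclohex-2-en-1-ol
Conditions: (R)-Me-CBS oxazaborolidine (cat.), BH3·SMe2, THF, −20 °C; MeOH, then aq work-up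
Reagents that add atoms: none
Why: Corey–Bakshi–Shibata reduction in which the α-methylated alkenyl arm acts as the large group and the CH2 arm as the small one, so the (R)-catalyst should give the (S)-carbinol, which is the 9β-oxygen.

Step 4
Reactants: 4 (S)-4,4-dimethoxy-2-methylcyclohex-2-en-1-ol
Product: 5 (S)-tert-butyl[(4,4-dimethoxy-2-methylcyclohex-2-en-1-yl)oxy]dimethylsilane
Conditions: TBSCl, imidazole, DMF, rt
Reagents that add atoms: tert-butyldimethylsilyl chloride, CC(C)(C)[Si](C)(C)Cl
Why: Imidazole-promoted silylation of a secondary allylic alcohol touches no stereocentre and installs the bulky group that later shields the β face.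

Step 5
Reactants: 5 (S)-tert-butyl[(4,4-dimethoxy-2-methylcyclohex-2-en-1-yl)oxy]dimethylsilane
Product: 6 (S)-4-(tert-butyldimethylsilyloxy)-3-methylcyclohex-2-en-1-one
Conditions: PPTS (cat.), acetone–H2O, rt
Reagents that add atoms: water, O
Why: Mild acid hydrolysis of the allylic dimethyl ketal through a conjugated oxocarbenium ion is much faster than cleavage of the secondary silyl ether, and it unmasks the C6 carbonyl in conjugation with C5=C10 without touching C9.

Step 6
Reactants: 7 ethyl 1-bromocyclobutane-1-carboxylate
Product: 8 cyclobut-1-ene-1-carboxylic acid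
Conditions: KOH (powder), toluene, reflux; then aq HCl
Reagents that add atoms: potassium hydroxide, [K+].[OH-]
Why: Classical dehydrobromination–saponification, in which E2 loss of HBr from the α-bromo ester gives the conjugated cyclobutene and hydroxide cleaves the ethyl ester in the same operation.

Step 7
Reactants: 8 cyclobut-1-ene-1-carboxylic acid
Product: 9 methyl cyclobut-1-ene-1-carboxylate
Conditions: MeI, K2CO3, DMF, 0 °C to rt
Reagents that add atoms: iodomethane, CI
Why: SN2 O-alkylation of the carboxylate avoids the acid and heat that the strained, polymerisable ester would not tolerate.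

Step 8
Reactants: 6 (S)-4-(tert-butyldimethylsilyloxy)-3-methylcyclohex-2-en-1-one; 9 methyl cyclobut-1-ene-1-carboxylate
Product: 10 cis-anti-cis photoadduct (methyl 7-(tert-butyldimethylsilyloxy)-6-methyl-10-oxotricyclo[4.4.0.0(2,5)]decane-2-carboxylate; C10 Me β and C1 α; C4 α and H5 β; 9β-OTBS)
Conditions: hν (medium-pressure Hg lamp, Pyrex filter, λ > 300 nm), 9 (3 equiv), toluene, −20 °C; filtration through basic Al2O3
Reagents that add atoms: none
Why: The twisted triplet of 6 should bond from its β-carbon C10 to the CH carbon C1 of 9, giving a 1,4-biradical made of the α-keto radical C5 and the tertiary ester-stabilised radical C4, which recombine to C5–C4 after intersystem crossing. The closest known reaction type is the intermolecular enone–alkene [2+2] photocycloaddition of 3-alkylcyclohexenones with cyclobutene-1-carboxylates. The single new ring, the central cyclobutane C1–C4–C5–C10, is closed by this biradical recombination in an untethered stepwise cycloaddition, and the ring of 9 is carried in unchanged as the outer half of a bicyclo[2.2.0]hexane. C10 is controlled by the C9 silyloxy group, which A(1,2) strain with the C10 methyl pushes pseudoaxial on the β face so that 9 approaches from the α face; C5 follows as the cis six–four fusion (any trans-fused adduct is epimerised on the alumina), and C1 and C4 are cis by the ring constraint of 9 and sit anti to the six-membered ring for steric reasons. The step needs head-to-head regiochemistry and α-facial selectivity: the acceptor ester, which makes the C4-centred biradical the one that closes, together with the avoidance of two adjacent quaternary carbons secures the first, and the bulky pseudoaxial silyl ether secures the second.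

Step 9
Reactants: 10 cis-anti-cis photoadduct; 11 tert-butyl bromoacetate
Product: 13 C7β-(tert-butoxycarbonylmethyl) photoadduct, via lithium enolate 12 (not isolated)
Conditions: LiN(i-Pr)2, THF, −78 °C; then 11, DMPU, −78 to −30 °C
Reagents that add atoms: none
Why: Kinetic enolate alkylation in which LiN(i-Pr)2 takes a proton from the open C7 methylene rather than the cyclobutane methine C5–H, the ester on quaternary C4 cannot enolise, no Michael acceptor exists while the diene is masked, attack on the convex β face is expected, and C7 is in any case equilibrated in step 10.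

Step 10
Reactants: 13 C7β-(tert-butoxycarbonylmethyl) photoadduct
Product: 15 trans keto diester (C6 ketone; C10 Me β and vinyl α; 9β-OTBS; C7β-CH2CO2t-Bu; C5β-C(=CH2)CO2Me), via cis-dialkenyl ketone 14 (not isolated)
Conditions: toluene (0.02 M, degassed), BHT (cat.), base-washed sealed tube, 185 °C; cool, then DBU (0.2 equiv), 60 °C
Reagents that add atoms: none
Why: Thermal cycloreversion of the bicyclo[2.2.0]hexane, in which homolysis of the strained central C1–C4 bond gives an ester-stabilised cyclohexane-1,4-diyl that cleaves C2–C3 (any C5–C10 cleavage gives a cyclodeca-1,5-dienone that returns to the same skeleton by Cope rearrangement), after which DBU equilibrates the ketone α-centres C5 and C7 to the chair with both side chains and the silyloxy group equatorial (H5 and H7 α).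

Step 11
Reactants: 15 trans keto diester
Product: 16 6β,15-diol (tert-butyl ester retained)
Conditions: i-Bu2AlH (3.5 equiv), CH2Cl2, −78 °C; aq KNaC4H4O6
Reagents that add atoms: none
Why: Low-temperature aluminium hydride reduction in which the ketone is attacked along the equatorial trajectory because the axial one is blocked by the syn-axial C10 methyl (3,3,5-trimethylcyclohexanone model), setting the axial 6β-alcohol, while the methyl enoate undergoes 1,2-reduction to the allylic alcohol and the hindered tert-butyl ester is spared, as in known methyl-over-tert-butyl ester selections.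

Step 12
Reactants: 16 6β,15-diol
Product: 17 6,15-bis(methoxymethyl) ether
Conditions: MOMCl, i-Pr2NEt, Bu4NI (cat.), CH2Cl2, 0 to 40 °C
Reagents that add atoms: chloromethyl methyl ether, COCCl
Why: Acetal-type protection with the small and very reactive MOMCl should reach even the hindered axial O6 under amine base, where no alkoxide forms that could lactonise onto C12.

Step 13
Reactants: 17 6,15-bis(methoxymethyl) ether
Product: 18 9β-alcohol
Conditions: Bu4NF, THF, rt to 45 °C
Reagents that add atoms: none
Why: Fluoride-induced desilylation is orthogonal to the acetals and the tert-butyl ester and frees only O9.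

Step 14
Reactants: 18 9β-alcohol
Product: 19 C9 ketone
Conditions: Dess–Martin periodinane, CH2Cl2, 0 °C to rt
Reagents that add atoms: none
Why: Dess–Martin oxidation converts the only free alcohol into the ketone under near-neutral conditions, and the C9 stereocentre, having done its directing work, is erased on purpose.

Step 15
Reactants: 19 C9 ketone
Product: 21 8α-hydroxy-9-ketone, via potassium enolate 20 (not isolated)
Conditions: KN(SiMe3)2, THF, −78 °C; 2-(phenylsulfonyl)-3-phenyloxaziridine, −78 °C; AcOH quench
Reagents that add atoms: 2-(phenylsulfonyl)-3-phenyloxaziridine, O=S(=O)(c1ccccc1)N1OC1c1ccccc1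
Why: Davis oxidation of the only possible enolate (C10 is quaternary), where the oxaziridine should reach C8 from the α face because the β face carries the syn-axial C10 methyl and C6 OMOM groups, giving the equatorial 8α-alcohol trans to the C7 side chain.

Step 16
Reactants: 21 8α-hydroxy-9-ketone
Product: 23 9-oxo-8α,12-lactone (trans-fused), via hydroxy acid 22 (not isolated)
Conditions: CF3CO2H–CH2Cl2 (1:9), 0 °C to rt; toluene azeotrope
Reagents that add atoms: none
Why: Acidolysis of the tert-butyl ester with loss of isobutene and 5-exo-trig lactonisation by the neighbouring equatorial 8α-hydroxyl close the trans γ-lactone, and the blocked O6 rules out the competing cis 6,12-lactone.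

Step 17
Reactants: 23 9-oxo-8α,12-lactone
Product: 24 9α-hydroxy lactone
Conditions: LiBH(s-Bu)3, THF, −78 °C; AcOH quench
Reagents that add atoms: none
Why: Bulky trialkylborohydride reduction in which LiBH(s-Bu)3 should attack the conformationally locked ketone along the equatorial (β) trajectory and give the axial 9α-alcohol cis to O8, as in the reduction of 4,4-dimethyl-3-keto triterpenoids to their axial alcohols, while the lactone is inert at −78 °C.

Step 18
Reactants: 24 9α-hydroxy lactone
Product: 25 9α-(tert-butyldimethylsilyloxy) lactone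
Conditions: TBSOTf, 2,6-lutidine, CH2Cl2, 0 °C
Reagents that add atoms: tert-butyldimethylsilyl triflate, CC(C)(C)[Si](C)(C)OS(=O)(=O)C(F)(F)F
Why: Silyl triflate silylation is reactive enough for the axial neopentyl-type alcohol and masks O9 for the enolate and acylation steps.

Step 19
Reactants: 25 9α-(tert-butyldimethylsilyloxy) lactone
Product: 29 α-methylene lactone (C11=C13), via lithium lactone enolate 26 (not isolated), via Mannich base 27 (not isolated), via methiodide 28 (not isolated)
Conditions: LiN(i-Pr)2, THF, −78 °C; CH2=NMe2 iodide, −78 °C to rt; MeI, CH2Cl2–MeOH, rt; aq NaHCO3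
Reagents that add atoms: N,N-dimethylmethyleneiminium iodide (Eschenmoser's salt), C=[N+](C)C.[I-]
Why: Eschenmoser methylenation, in which a Mannich reaction of the lactone enolate (the only acidic C–H left), N-methylation and Hofmann-type elimination install C13, and the transient C11 centre is destroyed in the same step.

Step 20
Reactants: 29 α-methylene lactone
Product: 31 6β,15-diol of the methylene lactone, via bis(bromomethyl) ether 30 (not isolated)
Conditions: Me2BBr, CH2Cl2, −78 °C; then aq NaHCO3–THF
Reagents that add atoms: none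
Why: Dimethylboron bromide cleaves acetal-type ethers at −78 °C through bromomethyl ethers that hydrolyse on work-up, conditions under which silyl ethers, lactones and alkenes are known to persist.

Step 21
Reactants: 31 6β,15-diol of the methylene lactone
Product: 32 15-O-triethylsilyl ether (6β-OH free)
Conditions: Et3SiCl (1.1 equiv), imidazole, CH2Cl2, −20 °C
Reagents that add atoms: chlorotriethylsilane, CC[Si](Cl)(CC)CC
Why: Chemoselective silylation, since the primary allylic alcohol reacts far faster than the axial, doubly flanked 6β-alcohol.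

Step 22
Reactants: 32 15-O-triethylsilyl ether; 33 angelic acid
Product: 35 6β-angelate, via mixed anhydride 34 (not isolated)
Conditions: 33, 2,4,6-trichlorobenzoyl chloride, Et3N, toluene, rt; then 32, 80 °C
Reagents that add atoms: none
Why: Yamaguchi-type mixed-anhydride esterification run without a nucleophilic catalyst, the protocol known to transfer the angeloyl group without Z-to-E isomerisation, and O6 is the only free hydroxyl.

Step 23
Reactants: 35 6β-angelate
Product: 36 9α,15-diol
Conditions: HF·pyridine, THF, 0 °C to rt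
Reagents that add atoms: none
Why: Acidic fluoride cleaves both silyl ethers, while the esters, the α-methylene lactone and the Z-alkene are inert to it.

Step 24
Reactants: 36 9α,15-diol
Product: 37 target CNP0277836.2
Conditions: MnO2 (activated, excess), CH2Cl2, rt
Reagents that add atoms: none
Why: MnO2 oxidises allylic alcohols selectively, so the primary allylic C15 alcohol becomes the enal and the saturated secondary 9α-alcohol stays.

Compound list
1 | 4-methoxy-2-methylphenol | Cc1cc(OC)ccc1O | starting material
2 | 4,4-dimethoxy-2-methylcyclohexa-2,5-dien-1-one | COC1(OC)C=CC(=O)C(C)=C1 | intermediate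
3 | 4,4-dimethoxy-2-methylcyclohex-2-en-1-one | COC1(OC)CCC(=O)C(C)=C1 | intermediate
4 | (S)-4,4-dimethoxy-2-methylcyclohex-2-en-1-ol | CC1=CC(OC)(OC)CC[C@@H]1O | intermediate
5 | (S)-tert-butyl[(4,4-dimethoxy-2-methylcyclohex-2-en-1-yl)oxy]dimethylsilane | CC1=CC(OC)(OC)CC[C@@H]1O[Si](C)(C)C(C)(C)C | intermediate
6 | (S)-4-(tert-butyldimethylsilyloxy)-3-methylcyclohex-2-en-1-one (9β-OTBS enone) | CC1=CC(=O)CC[C@@H]1O[Si](C)(C)C(C)(C)C | intermediate
7 | ethyl 1-bromocyclobutane-1-carboxylate | CCOC(=O)C1(Br)CCC1 | starting material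
8 | cyclobut-1-ene-1-carboxylic acid | OC(=O)C1=CCC1 | intermediate
9 | methyl cyclobut-1-ene-1-carboxylate | COC(=O)C1=CCC1 | intermediate
10 | cis-anti-cis photoadduct, methyl 7-(tert-butyldimethylsilyloxy)-6-methyl-10-oxotricyclo[4.4.0.0(2,5)]decane-2-carboxylate | COC(=O)[C@]12CC[C@H]1[C@]1(C)[C@@H](O[Si](C)(C)C(C)(C)C)CCC(=O)[C@@H]12 | intermediate
11 | tert-butyl bromoacetate | BrCC(=O)OC(C)(C)C | starting material
12 | lithium C6,C7-enolate of 10 | COC(=O)[C@]12CC[C@H]1[C@]1(C)[C@@H](O[Si](C)(C)C(C)(C)C)CC=C(O[Li])[C@@H]12 | intermediate (not isolated)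
13 | C7β-(tert-butoxycarbonylmethyl) photoadduct | COC(=O)[C@]12CC[C@H]1[C@]1(C)[C@@H](O[Si](C)(C)C(C)(C)C)C[C@@H](CC(=O)OC(C)(C)C)C(=O)[C@@H]12 | intermediate
14 | cis-dialkenyl ketone (vinyl and acrylate both α, H5 β) | C=C[C@]1(C)[C@@H](O[Si](C)(C)C(C)(C)C)C[C@@H](CC(=O)OC(C)(C)C)C(=O)[C@@H]1C(=C)C(=O)OC | intermediate (not isolated)
15 | trans keto diester (vinyl α, acrylate β, H5 and H7 α) | C=C[C@]1(C)[C@@H](O[Si](C)(C)C(C)(C)C)C[C@@H](CC(=O)OC(C)(C)C)C(=O)[C@H]1C(=C)C(=O)OC | intermediate
16 | 6β,15-diol | C=C[C@]1(C)[C@@H](O[Si](C)(C)C(C)(C)C)C[C@@H](CC(=O)OC(C)(C)C)[C@@H](O)[C@H]1C(=C)CO | intermediate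
17 | 6,15-bis(methoxymethyl) ether | C=C[C@]1(C)[C@@H](O[Si](C)(C)C(C)(C)C)C[C@@H](CC(=O)OC(C)(C)C)[C@@H](OCOC)[C@H]1C(=C)COCOC | intermediate
18 | 9β-alcohol | C=C[C@]1(C)[C@@H](O)C[C@@H](CC(=O)OC(C)(C)C)[C@@H](OCOC)[C@H]1C(=C)COCOC | intermediate
19 | C9 ketone | C=C[C@]1(C)C(=O)C[C@@H](CC(=O)OC(C)(C)C)[C@@H](OCOC)[C@H]1C(=C)COCOC | intermediate
20 | potassium C8,C9-enolate of 19 | C=C[C@]1(C)C(O[K])=C[C@@H](CC(=O)OC(C)(C)C)[C@@H](OCOC)[C@H]1C(=C)COCOC | intermediate (not isolated)
21 | 8α-hydroxy-9-ketone | C=C[C@]1(C)C(=O)[C@H](O)[C@@H](CC(=O)OC(C)(C)C)[C@@H](OCOC)[C@H]1C(=C)COCOC | intermediate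
22 | 8α-hydroxy-9-oxo acid | C=C[C@]1(C)C(=O)[C@H](O)[C@@H](CC(=O)O)[C@@H](OCOC)[C@H]1C(=C)COCOC | intermediate (not isolated)
23 | 9-oxo-8α,12-lactone (trans-fused, H7 α, H8 β) | C=C[C@]1(C)C(=O)[C@@H]2OC(=O)C[C@H]2[C@@H](OCOC)[C@H]1C(=C)COCOC | intermediate
24 | 9α-hydroxy lactone | C=C[C@]1(C)[C@H](O)[C@@H]2OC(=O)C[C@H]2[C@@H](OCOC)[C@H]1C(=C)COCOC | intermediate
25 | 9α-(tert-butyldimethylsilyloxy) lactone | C=C[C@]1(C)[C@H](O[Si](C)(C)C(C)(C)C)[C@@H]2OC(=O)C[C@H]2[C@@H](OCOC)[C@H]1C(=C)COCOC | intermediate
26 | lithium enolate of 25 | C=C[C@]1(C)[C@H](O[Si](C)(C)C(C)(C)C)[C@@H]2OC(O[Li])=C[C@H]2[C@@H](OCOC)[C@H]1C(=C)COCOC | intermediate (not isolated)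
27 | 11-(dimethylaminomethyl) lactone (C11 not defined, destroyed in the same step) | C=C[C@]1(C)[C@H](O[Si](C)(C)C(C)(C)C)[C@@H]2OC(=O)C(CN(C)C)[C@H]2[C@@H](OCOC)[C@H]1C(=C)COCOC | intermediate (not isolated)
28 | methiodide of 27 | C=C[C@]1(C)[C@H](O[Si](C)(C)C(C)(C)C)[C@@H]2OC(=O)C(C[N+](C)(C)C)[C@H]2[C@@H](OCOC)[C@H]1C(=C)COCOC.[I-] | intermediate (not isolated)
29 | α-methylene lactone | C=C[C@]1(C)[C@H](O[Si](C)(C)C(C)(C)C)[C@@H]2OC(=O)C(=C)[C@H]2[C@@H](OCOC)[C@H]1C(=C)COCOC | intermediate
30 | 6,15-bis(bromomethyl) ether | C=C[C@]1(C)[C@H](O[Si](C)(C)C(C)(C)C)[C@@H]2OC(=O)C(=C)[C@H]2[C@@H](OCBr)[C@H]1C(=C)COCBr | intermediate (not isolated)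
31 | 6β,15-diol of the methylene lactone | C=C[C@]1(C)[C@H](O[Si](C)(C)C(C)(C)C)[C@@H]2OC(=O)C(=C)[C@H]2[C@@H](O)[C@H]1C(=C)CO | intermediate
32 | 15-O-triethylsilyl ether | C=C[C@]1(C)[C@H](O[Si](C)(C)C(C)(C)C)[C@@H]2OC(=O)C(=C)[C@H]2[C@@H](O)[C@H]1C(=C)CO[Si](CC)(CC)CC | intermediate
33 | angelic acid, (Z)-2-methylbut-2-enoic acid | C/C=C(/C)C(=O)O | starting material
34 | angelic 2,4,6-trichlorobenzoic anhydride | C/C=C(/C)C(=O)OC(=O)c1c(Cl)cc(Cl)cc1Cl | intermediate (not isolated)
35 | 6β-angelate | C=C[C@]1(C)[C@H](O[Si](C)(C)C(C)(C)C)[C@@H]2OC(=O)C(=C)[C@H]2[C@@H](OC(=O)/C(C)=C\C)[C@H]1C(=C)CO[Si](CC)(CC)CC | intermediate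
36 | 9α,15-diol | C=C[C@]1(C)[C@H](O)[C@@H]2OC(=O)C(=C)[C@H]2[C@@H](OC(=O)/C(C)=C\C)[C@H]1C(=C)CO | intermediate
37 | CNP0277836.2 (6β-angeloyloxy-9α-hydroxy-15-oxoelema-1,3,11(13)-trien-8α,12-olide) | C=C[C@]1(C)[C@H](O)[C@@H]2OC(=O)C(=C)[C@H]2[C@@H](OC(=O)/C(C)=C\C)[C@H]1C(=C)C=O | target

Total step count: 24.
Longest linear sequence: 22 steps (steps 1–5 and 8–24).

Steps most likely to fail

**Step 8.**
- What may go wrong: erosion of facial selectivity at C10 (approach syn to the silyl ether), partial head-to-tail addition, and loss of the strained ester by oligomerisation. The adducts are diastereomers, so material rather than enantiopurity is at stake.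
- Route of the fallback: it sets out from 6, returns at 17, and forms the two bonds one after the other by ionic chemistry.
- C10–C1: copper-mediated conjugate vinylation of 6 (CH2=CHMgBr, CuBr·SMe2, Me3SiCl, THF, −78 °C) is reliably anti to a 4-silyloxy group. It sets C10 and gives the regiodefined trimethylsilyl enol ether F1.
- Coupling partner: 2-bromoallyl alcohol and MOMCl give 2-bromo-3-(methoxymethoxy)prop-1-ene F2.
- C5–C4: α-alkenylation of F1 with F2 under zerovalent-palladium catalysis (Pd2(dba)3, P(t-Bu)3, Bu3SnF, toluene, 80 °C), followed by DBU equilibration, gives the trans C5-alkenyl ketone F3.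
- C7: kinetic alkylation with 11 (LiN(i-Pr)2, THF, −78 °C) and DBU equilibration give the keto ester F4.
- C6 and return: LiBH(s-Bu)3, with no acrylate present, gives the 6β-alcohol F5, and MOMCl/i-Pr2NEt converts F5 into 17.

**Step 11.**
- What may go wrong: incomplete discrimination among three carbonyl groups. The aluminium 6β-alkoxide may close onto the methyl ester and stop at the lactol stage, the tert-butyl ester may be attacked, or too little equatorial attack may occur at C6.
- Route of the fallback: it sets out from 15, returns at 16, and separates the tasks.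
- Ketone only: Luche reduction (NaBH4, CeCl3·7H2O, MeOH, −40 °C) touches only the ketone. The 6β-alkoxide is allowed to close onto the neighbouring methyl ester to give the cis-fused 6β,15-lactone F6, in which O6 is tied up and cannot reach C12.
- Lactone: one equivalent of i-Bu2AlH at −78 °C takes this lactone, far more reactive than the tert-butyl ester, to the lactol F7.
- Return: a second Luche reduction of the open hydroxy-enal form of F7 gives 16.

**Step 22.**
- What may go wrong: sluggish acylation of the axial O6, which is flanked by C5 and C7 and is syn-axial to the C10 methyl. Under forcing conditions this may lead to Z-to-E isomerisation of the acyl group or to migration of the lactone from O8 to O6.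
- Route of the fallback: it sets out from 32, returns at 35, and builds the alkene after the acylation.
- Acylation: O6 is esterified with 2-[bis(2,2,2-trifluoroethoxy)phosphoryl]propanoic acid (DCC, DMAP, CH2Cl2), an acid that has no alkene to isomerise, to give the phosphonopropionate F8.
- Olefination and return: Still–Gennari olefination of F8 (KN(SiMe3)2, 18-crown-6, THF, −78 °C; acetaldehyde) forms the Z-trisubstituted alkene on the ester already in place and gives 35.

Further compounds
F1 | step 8 | trimethylsilyl enol ether (C5=C6) of the 10α-vinyl-10β-methyl-9β-silyloxy cyclohexanone | C=C[C@]1(C)[C@@H](O[Si](C)(C)C(C)(C)C)CCC(O[Si](C)(C)C)=C1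
F2 | step 8 | 2-bromo-3-(methoxymethoxy)prop-1-ene | C=C(Br)COCOC
F3 | step 8 | trans C5β-[3-(methoxymethoxy)prop-1-en-2-yl] ketone | C=C[C@]1(C)[C@@H](O[Si](C)(C)C(C)(C)C)CCC(=O)[C@H]1C(=C)COCOC
F4 | step 8 | C7β-(tert-butoxycarbonylmethyl) keto ester | C=C[C@]1(C)[C@@H](O[Si](C)(C)C(C)(C)C)C[C@@H](CC(=O)OC(C)(C)C)C(=O)[C@H]1C(=C)COCOC
F5 | step 8 | 6β-alcohol with 15-OMOM | C=C[C@]1(C)[C@@H](O[Si](C)(C)C(C)(C)C)C[C@@H](CC(=O)OC(C)(C)C)[C@@H](O)[C@H]1C(=C)COCOC
F6 | step 11 | cis-fused 6β,15-lactone (α-methylene-γ-lactone, tert-butyl ester retained) | C=C[C@]1(C)[C@@H](O[Si](C)(C)C(C)(C)C)C[C@@H](CC(=O)OC(C)(C)C)[C@H]2OC(=O)C(=C)[C@@H]12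
F7 | step 11 | 6β,15-lactol (anomeric centre not defined) | C=C[C@]1(C)[C@@H](O[Si](C)(C)C(C)(C)C)C[C@@H](CC(=O)OC(C)(C)C)[C@H]2OC(O)C(=C)[C@@H]12
F8 | step 22 | 6β-O-{2-[bis(2,2,2-trifluoroethoxy)phosphoryl]propanoyl} ester (α-carbon of the acyl group not defined) | C=C[C@]1(C)[C@H](O[Si](C)(C)C(C)(C)C)[C@@H]2OC(=O)C(=C)[C@H]2[C@@H](OC(=O)C(C)P(=O)(OCC(F)(F)F)OCC(F)(F)F)[C@H]1C(=C)CO[Si](CC)(CC)CC
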